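## Analysis of the target

Target 19 is a 4-arylflavan-3-ol. Its chroman core (O1, C2, C3, C4, C4a, C8a) is fused to ring A (7-OH), carries the 4-hydroxyphenyl ring B on C2 and a hydroxyl on C3, and bears on C4 the resorcinol ring D (D1 bonded to C4, OH on D2 and D4). D6 carries an (E)-styryl arm that ends in the catechol ring E. The three contiguous stereocentres are (2R,3S,4S): ring B and ring D lie on one face of the pyran ring and the 3-OH on the other, so the array is 2,3-trans-3,4-trans with all three substituents equatorial. The sensitive parts are six free phenols (one of them an air-sensitive catechol), an electron-rich (E)-stilbene that rules out hydrogenolysis, and the benzylic C2–O1 ether, which can ionise under acid because ring B is para-oxygenated. The synthesis is hard for three reasons: ring D is di-ortho-substituted next to C4, so every bond made at C3 or C4 is made beside a crowded arene; three stereocentres must be related to one another; and the phenol protection must come off without touching the stilbene. The strategy rests on the C3–C4 bond: it lies between the ether carbon C2 (bearing ring B) and C4 (bearing rings A and D), so it can be made as the C3=C4 double bond of a 4-aryl-2H-chromene by olefin metathesis. One syn addition across that double bond, steered by ring B, then sets C3 and C4 together.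

## Retrosynthetic reasoning

**19 ⇒ 18 (six O–benzyl bonds).** All phenols are carried as benzyl ethers, which survive organomagnesium reagents, titanium and ruthenium carbenes, hydroboration and palladium catalysis. They are removed last by a low-temperature Lewis-acid debenzylation with a cation scavenger, because hydrogenolysis would saturate the stilbene. The 3-OH needs no protection.

**18 ⇒ 15 + 17 (D6–Cα bond of the stilbene).** The stilbene would not survive metathesis or hydroboration, so it is attached afterwards by a Heck reaction, which gives the E-alkene directly. The bromine on D6 of 15 is inert in all earlier steps. Styrene 17 comes from aldehyde 16 by Wittig methylenation.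

**15 ⇒ 13 (C3–O and C4–H bonds).** Hydroboration–oxidation of the C3=C4 bond adds H and OH syn, from the face opposite ring B. One stereocentre (C2) therefore controls the other two, and the anti-Markovnikov sense puts oxygen on C3 and hydrogen on the diaryl-substituted C4.

**13 ⇒ 12 (C3=C4, the pyran ring).** Ring-closing metathesis joins the vinyl group on C2 and the 1-arylvinyl group on ring A. This cut is preferred because both alkenes are easily installed, the ring is six-membered, and C2 is untouched by the reaction.

**12 ⇒ 11 (C4=CH2).** The 1,1-diarylethene comes from diaryl ketone 11 by titanium-mediated methylenation. The ketone is wanted in any case for the next disconnection.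

**11 ⇒ 6 + 9 (O1–C8a bond).** The aryl ether is cut at the aromatic carbon, not at C2. Cutting O1–C2 would mean creating the stereocentre in the bond-forming step on a crowded phenol, after protecting and releasing O1. Cutting O1–C8a lets C2 arrive already resolved in alcohol 9, and the ketone of 6 activates the ortho fluorine for nucleophilic aromatic substitution. No protecting group on O1 is needed and the C–O bond of 9 is never broken.

**6 ⇒ 5 ⇒ 2 + 3; 2 ⇒ 1 (C4–D1 bond).** The ketone comes from oxidation of carbinol 5, made by adding the arylmagnesium species 4 (from iodide 2 by iodine–magnesium exchange) to aldehyde 3. Iodination of 1 fixes the ring D substitution pattern, and selective exchange at iodine keeps the bromine for the Heck step.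

**9 ⇒ 8 ⇒ 7 (C2–C3 bond and the C2 configuration).** Vinyl addition to aldehyde 7 gives racemic 8. A lipase resolution leaves the (S)-alcohol 9.

## Alternatives that were turned down

**Alternative 1: ring D built last by cyclobutenone benzannulation.**
- Disconnection: ring D itself is cut at D2–D3 and D4–D5 (D1–D2 is broken and re-made), so the arene is assembled on a flavan that already carries C2, C3 and C4.
- Forward key step: heating cyclobutenone A1 (flavan-4-yl on its sp3 carbon, styryl arm on the adjacent alkene carbon) with silyloxyalkyne A2 should give phenol A3. The sequence is four-electron ring opening, [2+2] addition of the alkyne, a second ring opening, six-electron closure and tautomerisation.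
- For: the substitution pattern of ring D is fixed by the mechanism. The stereotriad is finished before any crowded arene exists, so no reaction has to be run beside a di-ortho-substituted ring; on that point it is stronger than the chosen route.
- Against: A1 is itself a late, chiral intermediate. Making it requires a stereocontrolled C–C bond at flavan C4 and prior installation of the stilbene arm, so the sequence is long and linear, with all valuable material committed before a thermal cascade. After the first ring opening, the flavan C4–H lies within reach of a 1,5-hydrogen shift. The differentiation of the D2 and D4 oxygens that the method provides is not needed here.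
- Comparison: the chosen route takes ring D intact from 1, is convergent, and puts its risk into a catalytic ring closure with close precedent.

**Alternative 2: ortho-quinone methide [4+2] cycloaddition with a styrylboronate.**
- Disconnection: O1–C2 and C3–C4 are cut together.
- Forward key step: benzhydrol A4 is ionised by a chiral Brønsted acid to ortho-quinone methide A5, which adds (E)-styrylboronate A6 to give the 3-borylflavan A7. Oxidation of A7 would give 15.
- For: it is clearly stronger in step economy, since 15 would be reached in about half the steps, and it forms the ring and all three stereocentres in one operation.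
- Against: a β-boryl styrene is a weaker and differently polarised 2π partner than the styrenes and enol ethers on which this cycloaddition is established. After C3–C4 bond formation the benzylic cation at C2 is β to boron, so loss of the boryl group to an open-chain 1,3-diarylpropene competes with ring closure. The methide carbon of A5 carries a twisted, di-ortho-substituted aryl group, and one catalyst would have to control face, endo/exo and enantioselectivity against that bias.
- Comparison: the chosen route offers three separately controlled events (resolution for C2, metathesis, substrate-directed syn addition), each of a known reaction type.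

**Alternative 3: chiral-pool route from D-tyrosine with para-quinone methide cyclisation.**
- Disconnection: O1–C2 is cut; ring B, C2, C3 and C4 come from D-tyrosine A8.
- Forward key step: a silver-based oxidant converts the free phenol of propanol A9 into para-quinone methide A10; fluoride then releases the ring A phenoxide, which adds to C2 to give flavan A11.
- For: C3 comes from an amino acid, and the cyclisation is a reversible conjugate addition that should settle on the 2,3-trans isomer; on the source of chirality and on thermodynamic control at C2 it is attractive.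
- Against: a quinone methide from a phenol without ortho substituents is prone to radical coupling and oligomerisation. The product A11 again carries a free para-hydroxybenzylic ether that the same oxidant can attack, and the stilbene must survive the oxidation. C4 has to be set earlier, in an open-chain diarylmethine next to C3, with no evident control element. A8 is the unnatural enantiomer, and the sequence from it to A9 is long.
- Comparison: the chosen route ties C4 to C3 in one syn addition and needs no oxidation in the presence of free phenols.

Key step: step 8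

Remark: 1, 3, 7 and 16 are taken to be catalogue chemicals.
Remark: Candida antarctica lipase B is assumed to acylate the (R)-enantiomer of 8 (aryl as the large, vinyl as the medium group), as with 1-arylethanols, leaving (S)-9; if the preference were the opposite, the acetate would be hydrolysed and carried on instead.

## Route

**Step 1**
Reactants: 1 1,3-bis(benzyloxy)-5-bromobenzene
Product: 2 1,5-bis(benzyloxy)-3-bromo-2-iodobenzene
Conditions: NIS, MeCN, 0 °C → rt, dark
Reagents that add atoms: N-iodosuccinimide, O=C1CCC(=O)N1I
Why: Electrophilic aromatic iodination; the position para to one benzyloxy group and ortho to the other (next to Br) should be attacked in preference to the more crowded position between the two ethers, so iodine enters at the future D1; the benzyl phenyl rings are not activated enough to react.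

**Step 2**
Reactants: 2 1,5-bis(benzyloxy)-3-bromo-2-iodobenzene; 3 4-(benzyloxy)-2-fluorobenzaldehyde
Product: 5 [4-(benzyloxy)-2-fluorophenyl][2,4-bis(benzyloxy)-6-bromophenyl]methanol (racemic), via arylmagnesium chloride 4 (not isolated)
Conditions: iPrMgCl·LiCl, THF, −40 °C; then 3, −40 → 0 °C; aq. NH4Cl
Reagents that add atoms: none
Why: Iodine–magnesium exchange is much faster at C–I than at C–Br, and the arylmagnesium 4, unlike the aryllithium, should not expel halide to an aryne below 0 °C; Grignard 1,2-addition to the aldehyde forms the C4–D1 bond. The carbinol centre is racemic and is removed in step 3.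

**Step 3**
Reactants: 5 [4-(benzyloxy)-2-fluorophenyl][2,4-bis(benzyloxy)-6-bromophenyl]methanol
Product: 6 [4-(benzyloxy)-2-fluorophenyl][2,4-bis(benzyloxy)-6-bromophenyl]methanone
Conditions: Dess–Martin periodinane, CH2Cl2, rt
Reagents that add atoms: none
Why: Dess–Martin oxidation of a secondary diaryl carbinol to the ketone; there is no enolisable position and no group sensitive to the mildly acidic medium.

**Step 4**
Reactants: 7 4-(benzyloxy)benzaldehyde
Product: 8 rac-1-[4-(benzyloxy)phenyl]prop-2-en-1-ol
Conditions: vinylmagnesium bromide, THF, −78 → 0 °C; aq. NH4Cl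
Reagents that add atoms: vinylmagnesium bromide, C=C[Mg]Br
Why: Grignard 1,2-addition to an aromatic aldehyde forms the C2–C3 bond; the buffered quench avoids acid-promoted allylic transposition of the para-alkoxybenzylic alcohol. The new centre is racemic and is resolved in step 5.

**Step 5**
Reactants: 8 rac-1-[4-(benzyloxy)phenyl]prop-2-en-1-ol
Product: 9 (S)-1-[4-(benzyloxy)phenyl]prop-2-en-1-ol
Conditions: Novozym 435 (immobilised Candida antarctica lipase B), vinyl acetate, MTBE, 30 °C, stopped just past half conversion; Et3N-washed silica
Reagents that add atoms: none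
Why: Lipase-catalysed kinetic resolution by transesterification: the enzyme acylates the (R)-enantiomer, so the (S)-alcohol, whose carbinol carbon becomes C2, should remain in high enantiomeric purity once conversion slightly exceeds one half. No new stereocentre is made; the existing one is resolved.

**Step 6**
Reactants: 6 [4-(benzyloxy)-2-fluorophenyl][2,4-bis(benzyloxy)-6-bromophenyl]methanone; 9 (S)-1-[4-(benzyloxy)phenyl]prop-2-en-1-ol
Product: 11 (S)-[4-(benzyloxy)-2-({1-[4-(benzyloxy)phenyl]prop-2-en-1-yl}oxy)phenyl][2,4-bis(benzyloxy)-6-bromophenyl]methanone, via sodium alkoxide 10 (not isolated)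
Conditions: 9, NaH, THF–DMF, 0 °C; then 6, 0 °C → rt
Reagents that add atoms: none
Why: Nucleophilic aromatic substitution (addition–elimination): the alkoxide adds at the C–F carbon ortho to the ketone, and the carbonyl, which stays conjugated with ring A because ring D is twisted out of plane, takes up the charge of the Meisenheimer adduct; fluoride leaves far more readily than the bromide on the twisted, electron-rich ring D. The C–O bond of 9 is not broken, so the configuration of the future C2 is retained, and O1–C8a is formed without protecting O1.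

**Step 7**
Reactants: 11 (S)-[4-(benzyloxy)-2-({1-[4-(benzyloxy)phenyl]prop-2-en-1-yl}oxy)phenyl][2,4-bis(benzyloxy)-6-bromophenyl]methanone
Product: 12 (S)-1,5-bis(benzyloxy)-2-{1-[4-(benzyloxy)-2-({1-[4-(benzyloxy)phenyl]prop-2-en-1-yl}oxy)phenyl]ethenyl}-3-bromobenzene
Conditions: Cp2Ti(μ-CH2)(μ-Cl)AlMe2 (Tebbe reagent), pyridine, THF, −40 → 0 °C; aq. NaOH
Reagents that add atoms: Tebbe reagent Cp2Ti(μ-CH2)(μ-Cl)AlMe2, C[Al](C)C[Ti](Cl)(C1C=CC=C1)C1C=CC=C1 (drawn in its open form; supplies the CH2)
Why: Tebbe methylenation: the titanium methylidene adds across C=O and the oxatitanacyclobutane collapses to the 1,1-diarylethene, a reaction that copes with hindered, non-enolisable diaryl ketones better than a Wittig reaction. Pyridine and THF tie up the aluminium by-product so that the allylic benzylic ether is not ionised, and at or below 0 °C the vinyl group is left alone.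

**Step 8 (key step)**
Reactants: 12 (S)-1,5-bis(benzyloxy)-2-{1-[4-(benzyloxy)-2-({1-[4-(benzyloxy)phenyl]prop-2-en-1-yl}oxy)phenyl]ethenyl}-3-bromobenzene
Product: 13 (2S)-7-(benzyloxy)-2-[4-(benzyloxy)phenyl]-4-[2,4-bis(benzyloxy)-6-bromophenyl]-2H-chromene
Conditions: second-generation Hoveyda–Grubbs catalyst RuCl2(H2IMes)(=CH-C6H4-2-OiPr) (10 mol % in two portions), 1,4-benzoquinone (20 mol %), toluene (0.005 M), 60–80 °C, Ar sparge, dark
Reagents that add atoms: none
Why: Ring-closing olefin metathesis: the catalyst exchanges its benzylidene for the monosubstituted vinyl group on the future C2, giving a ruthenium alkylidene at C3; this adds intramolecularly to the 1,1-diarylethene in a [2+2] step that places the fully substituted C4 at the β-position of the ruthenacyclobutane, and cycloreversion releases the C3=C4 bond and a ruthenium methylidene that carries the chain, the two terminal CH2 groups leaving as ethylene. The closest known reaction type is the ring-closing metathesis of aryl allyl ethers bearing an ortho 1-substituted vinyl group to 4-substituted 2H-chromenes. The pyran ring is closed as a six-membered ring with the new double bond inside the ring; both alkenes hang from adjacent carbons of ring A (C8a through O1, and C4a), so the reacting ends are held close and closure should win over intermolecular metathesis at high dilution with ethylene swept out. No stereocentre is formed; C2 is not part of the bonds made or broken and keeps the configuration brought in by 9. Three selectivities are needed: cyclisation over oligomerisation (dilution), no migration of the vinyl double bond towards the ether oxygen (1,4-benzoquinone scavenges ruthenium hydrides), and no loss of configuration at C2 by acid-induced ionisation of C2–O1 or by light- or heat-induced electrocyclic opening of the chromene (base-washed glassware, exclusion of light, the lowest temperature that sustains turnover). The ortho bromine and benzyloxy group of ring D shield the 1,1-disubstituted alkene, which is why a phosphine-free, thermally robust catalyst and some heating are chosen.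

**Step 9**
Reactants: 13 (2S)-7-(benzyloxy)-2-[4-(benzyloxy)phenyl]-4-[2,4-bis(benzyloxy)-6-bromophenyl]-2H-chromene
Product: 15 (2R,3S,4S)-7-(benzyloxy)-2-[4-(benzyloxy)phenyl]-4-[2,4-bis(benzyloxy)-6-bromophenyl]chroman-3-ol, via alkylborane 14 (not isolated)
Conditions: BH3·SMe2, THF, 0 °C → rt; then NaBO3·4H2O, THF/H2O, rt
Reagents that add atoms: borane–dimethyl sulfide, C[S+](C)[BH3-] (boron of 14); sodium perborate tetrahydrate, [Na+].[Na+].O[B-]1(O)OO[B-](O)(O)OO1 (oxygen of 15)
Why: Hydroboration–oxidation: borane adds in a concerted syn fashion, boron to the less substituted C3 and hydrogen to the diaryl-substituted C4, from the face opposite ring B on C2. Oxidation of C–B with retention gives the 3-OH trans to ring B; because H and B entered on the same face, ring D ends up trans to the hydroxyl and cis to ring B (2,3-trans-3,4-trans). Perborate is mild enough to leave the aryl bromide and the ethers untouched.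

**Step 10**
Reactants: 16 3,4-bis(benzyloxy)benzaldehyde
Product: 17 1,2-bis(benzyloxy)-4-ethenylbenzene
Conditions: Ph3PCH3Br, KOtBu, THF, 0 °C → rt
Reagents that add atoms: methyltriphenylphosphonium bromide, C[P+](c1ccccc1)(c1ccccc1)c1ccccc1.[Br-]
Why: Wittig methylenation of an aromatic aldehyde with the non-stabilised ylide.

**Step 11**
Reactants: 15 (2R,3S,4S)-7-(benzyloxy)-2-[4-(benzyloxy)phenyl]-4-[2,4-bis(benzyloxy)-6-bromophenyl]chroman-3-ol; 17 1,2-bis(benzyloxy)-4-ethenylbenzene
Product: 18 (2R,3S,4S)-7-(benzyloxy)-2-[4-(benzyloxy)phenyl]-4-{2,4-bis(benzyloxy)-6-[(E)-2-(3,4-bis(benzyloxy)phenyl)ethenyl]phenyl}chroman-3-ol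
Conditions: Pd2(dba)3 (2.5 mol %), [HP(t-Bu)3]BF4 (10 mol %), Cy2NMe, 1,4-dioxane, 80 °C, dark
Reagents that add atoms: none
Why: Mizoroki–Heck reaction: zerovalent palladium inserts into the C–Br bond at D6, the aryl group adds to the unsubstituted terminus of the styrene and syn β-hydride elimination gives the (E)-stilbene. The bulky electron-rich phosphine copes with the ortho-substituted bromide, and the tertiary amine is too weak a base to turn the free 3-OH into an alkoxide that could couple with the aryl halide.

**Step 12**
Reactants: 18 (2R,3S,4S)-7-(benzyloxy)-2-[4-(benzyloxy)phenyl]-4-{2,4-bis(benzyloxy)-6-[(E)-2-(3,4-bis(benzyloxy)phenyl)ethenyl]phenyl}chroman-3-ol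
Product: 19 (2R,3S,4S)-4-{2-[(E)-2-(3,4-dihydroxyphenyl)ethenyl]-4,6-dihydroxyphenyl}-2-(4-hydroxyphenyl)chroman-3,7-diol (CNP0170061.1)
Conditions: BCl3 (excess), pentamethylbenzene (excess), CH2Cl2, −78 °C, dark; MeOH quench at −78 °C; Sephadex LH-20 under Ar
Reagents that add atoms: none
Why: Lewis-acid cleavage of the six aryl benzyl ethers, with pentamethylbenzene as a non-basic scavenger that captures the benzyl cations before they alkylate the electron-rich rings or the stilbene; hydrogenolysis is ruled out by the alkene. At −78 °C the stilbene and the three stereocentres should not be involved, and the 3-O-boron species formed first withdraws electron density from C2, which disfavours ionisation of C2–O1.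

## Compound list

1 | 1,3-bis(benzyloxy)-5-bromobenzene | Brc1cc(OCc2ccccc2)cc(OCc2ccccc2)c1 | starting material
2 | 1,5-bis(benzyloxy)-3-bromo-2-iodobenzene | Ic1c(Br)cc(OCc2ccccc2)cc1OCc1ccccc1 | intermediate
3 | 4-(benzyloxy)-2-fluorobenzaldehyde | O=Cc1ccc(OCc2ccccc2)cc1F | starting material
4 | [2,4-bis(benzyloxy)-6-bromophenyl]magnesium chloride (LiCl complex) | Cl[Mg]c1c(Br)cc(OCc2ccccc2)cc1OCc1ccccc1 | intermediate (not isolated)
5 | [4-(benzyloxy)-2-fluorophenyl][2,4-bis(benzyloxy)-6-bromophenyl]methanol (racemic) | OC(c1ccc(OCc2ccccc2)cc1F)c1c(Br)cc(OCc2ccccc2)cc1OCc1ccccc1 | intermediate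
6 | [4-(benzyloxy)-2-fluorophenyl][2,4-bis(benzyloxy)-6-bromophenyl]methanone | O=C(c1ccc(OCc2ccccc2)cc1F)c1c(Br)cc(OCc2ccccc2)cc1OCc1ccccc1 | intermediate
7 | 4-(benzyloxy)benzaldehyde | O=Cc1ccc(OCc2ccccc2)cc1 | starting material
8 | rac-1-[4-(benzyloxy)phenyl]prop-2-en-1-ol | C=CC(O)c1ccc(OCc2ccccc2)cc1 | intermediate
9 | (S)-1-[4-(benzyloxy)phenyl]prop-2-en-1-ol | C=C[C@H](O)c1ccc(OCc2ccccc2)cc1 | intermediate
10 | sodium (S)-1-[4-(benzyloxy)phenyl]prop-2-en-1-olate | [Na+].C=C[C@H]([O-])c1ccc(OCc2ccccc2)cc1 | intermediate (not isolated)
11 | (S)-[4-(benzyloxy)-2-({1-[4-(benzyloxy)phenyl]prop-2-en-1-yl}oxy)phenyl][2,4-bis(benzyloxy)-6-bromophenyl]methanone | C=C[C@H](Oc1cc(OCc2ccccc2)ccc1C(=O)c1c(OCc2ccccc2)cc(OCc2ccccc2)cc1Br)c1ccc(OCc2ccccc2)cc1 | intermediate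
12 | (S)-1,5-bis(benzyloxy)-2-{1-[4-(benzyloxy)-2-({1-[4-(benzyloxy)phenyl]prop-2-en-1-yl}oxy)phenyl]ethenyl}-3-bromobenzene (diene, precursor of the key step) | C=C[C@H](Oc1cc(OCc2ccccc2)ccc1C(=C)c1c(OCc2ccccc2)cc(OCc2ccccc2)cc1Br)c1ccc(OCc2ccccc2)cc1 | intermediate
13 | (2S)-7-(benzyloxy)-2-[4-(benzyloxy)phenyl]-4-[2,4-bis(benzyloxy)-6-bromophenyl]-2H-chromene (product of the key step) | c1ccccc1COc1ccc(cc1)[C@H]1Oc2cc(OCc3ccccc3)ccc2C(c2c(OCc3ccccc3)cc(OCc3ccccc3)cc2Br)=C1 | intermediate
14 | (2S,3S,4S)-3-boryl analogue of 15 (BH2 on C3 in place of OH; 2,3-trans-3,4-trans) | c1ccccc1COc1ccc(cc1)[C@H]1Oc2cc(OCc3ccccc3)ccc2[C@@H](c2c(OCc3ccccc3)cc(OCc3ccccc3)cc2Br)[C@@H]1B | intermediate (not isolated)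
15 | (2R,3S,4S)-7-(benzyloxy)-2-[4-(benzyloxy)phenyl]-4-[2,4-bis(benzyloxy)-6-bromophenyl]chroman-3-ol | c1ccccc1COc1ccc(cc1)[C@H]1Oc2cc(OCc3ccccc3)ccc2[C@@H](c2c(OCc3ccccc3)cc(OCc3ccccc3)cc2Br)[C@@H]1O | intermediate
16 | 3,4-bis(benzyloxy)benzaldehyde | O=Cc1ccc(OCc2ccccc2)c(OCc2ccccc2)c1 | starting material
17 | 1,2-bis(benzyloxy)-4-ethenylbenzene | C=Cc1ccc(OCc2ccccc2)c(OCc2ccccc2)c1 | intermediate
18 | (2R,3S,4S)-7-(benzyloxy)-2-[4-(benzyloxy)phenyl]-4-{2,4-bis(benzyloxy)-6-[(E)-2-(3,4-bis(benzyloxy)phenyl)ethenyl]phenyl}chroman-3-ol | c1ccccc1COc1ccc(cc1)[C@H]1Oc2cc(OCc3ccccc3)ccc2[C@@H](c2c(OCc3ccccc3)cc(OCc3ccccc3)cc2/C=C/c2ccc(OCc3ccccc3)c(OCc3ccccc3)c2)[C@@H]1O | intermediate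
19 | (2R,3S,4S)-4-{2-[(E)-2-(3,4-dihydroxyphenyl)ethenyl]-4,6-dihydroxyphenyl}-2-(4-hydroxyphenyl)chroman-3,7-diol (CNP0170061.1) | Oc1ccc([C@H]2Oc3cc(O)ccc3[C@@H](c3c(O)cc(O)cc3/C=C/c3ccc(O)c(O)c3)[C@@H]2O)cc1 | target

## Step count and least certain steps

Total: 12 steps. Longest linear sequence: 9 steps (steps 1, 2, 3, 6, 7, 8, 9, 11, 12).

**Step 8 (key step).**
- What may go wrong: slow engagement of the 1,1-diarylethene, which is shielded by the ortho bromine and benzyloxy group of ring D, so that the carbene formed at the vinyl group is consumed by intermolecular metathesis or decays. Prolonged heating may also erode the configuration at C2 through reversible electrocyclic opening of the chromene or through trace-acid ionisation of C2–O1.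
- Fallback: set out from ketone 11 and close the same C3=C4 bond by alkylidene-mediated carbonyl olefination. One equivalent of Mo(=CHCMe2Ph)(=N-2,6-iPr2C6H3)[OCMe(CF3)2]2 in benzene at 20 °C transfers its carbene to the vinyl terminus, and the new metal alkylidene then olefinates the diaryl ketone intramolecularly. This gives 13 directly, at room temperature and without the hindered alkene as a partner. It comes back to the route at 13 and makes no new isolated compound (F0).

**Step 12.**
- What may go wrong: Lewis-acid cleavage of the benzylic C2–O1 bond of the pyran ring, which is a para-alkoxybenzylic aryl ether like the ones being removed. The resulting C2 cation may be captured by the scavenger, or the ring may reclose with loss of configuration. Acid-induced addition to the stilbene is a lesser concern.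
- Fallback: set out from 15 and debenzylate by hydrogenolysis before any alkene is present.
  - Miyaura borylation (B2pin2, Pd(dppf)Cl2, KOAc, dioxane, 90 °C) gives the arylboronate F1.
  - H2 over Pd(OH)2/C in THF/MeOH removes the four benzyl groups to give the pentahydroxy boronate F2.
  - Suzuki–Miyaura coupling (Pd(OAc)2, SPhos, K3PO4, degassed THF/H2O, 50 °C) with the (E)-bromoalkene F3 gives the bis-silyl ether F4. F3 is made from commercial 3,4-bis(tert-butyldimethylsilyloxy)benzaldehyde by Takai olefination with CHBr3/CrCl2.
  - Et3N·3HF in THF then gives 19, where the fallback rejoins the route.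

**Step 9.**
- What may go wrong: sluggish hydroboration beside the di-ortho-substituted ring D; under forcing conditions, elimination across the C3–boron/C2–O1 pair with opening of the pyran ring; or partial attack on the face of ring B, giving poor facial selectivity.

**Step 6.**
- What may go wrong: slow substitution at a fluoride whose activating carbonyl is shielded by ring D and made less electron-poor by the para-benzyloxy group, so that base-induced isomerisation of the allylic alkoxide 10 to a saturated ketone enolate competes.
- Fallback: set out from aldehyde 3, whose formyl group activates the fluoride more strongly and is unhindered.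
  - Alkoxide 10 (from 9 and NaH, THF, 0 °C) displaces fluoride to give the aldehyde ether F5.
  - Arylmagnesium 4 (from 2, as in step 2) adds to F5 to give the carbinol F6.
  - Dess–Martin oxidation then gives 11, where the route is rejoined.

**Step 7.**
- What may go wrong: incomplete methylenation of the carbonyl, which is flanked by three ortho substituents, or ionisation of the allylic benzylic C–O bond by the aluminium Lewis acid, with racemisation or allylic transposition.
- Fallback: set out from 11. The organocerium reagent from MeMgBr and anhydrous CeCl3 (THF, −78 °C) adds to the ketone to give the tertiary alcohol F7. Burgess reagent (benzene, 50 °C) dehydrates it in the only possible direction to give 12, where the route is rejoined.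

## Further compounds

F0 | step 8 | none | none
F1 | step 12 | (2R,3S,4S)-7-(benzyloxy)-2-[4-(benzyloxy)phenyl]-4-[2,4-bis(benzyloxy)-6-(4,4,5,5-tetramethyl-1,3,2-dioxaborolan-2-yl)phenyl]chroman-3-ol | c1ccccc1COc1ccc(cc1)[C@H]1Oc2cc(OCc3ccccc3)ccc2[C@@H](c2c(OCc3ccccc3)cc(OCc3ccccc3)cc2B2OC(C)(C)C(C)(C)O2)[C@@H]1O
F2 | step 12 | (2R,3S,4S)-4-[2,4-dihydroxy-6-(4,4,5,5-tetramethyl-1,3,2-dioxaborolan-2-yl)phenyl]-2-(4-hydroxyphenyl)chroman-3,7-diol | Oc1ccc(cc1)[C@H]1Oc2cc(O)ccc2[C@@H](c2c(O)cc(O)cc2B2OC(C)(C)C(C)(C)O2)[C@@H]1O
F3 | step 12 | (E)-4-(2-bromoethenyl)-1,2-bis(tert-butyldimethylsilyloxy)benzene | Br/C=C/c1ccc(O[Si](C)(C)C(C)(C)C)c(O[Si](C)(C)C(C)(C)C)c1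
F4 | step 12 | 3,4-bis-O-(tert-butyldimethylsilyl) ether of 19 on ring E | Oc1ccc(cc1)[C@H]1Oc2cc(O)ccc2[C@@H](c2c(O)cc(O)cc2/C=C/c2ccc(O[Si](C)(C)C(C)(C)C)c(O[Si](C)(C)C(C)(C)C)c2)[C@@H]1O
F5 | step 6 | (S)-4-(benzyloxy)-2-({1-[4-(benzyloxy)phenyl]prop-2-en-1-yl}oxy)benzaldehyde | C=C[C@H](Oc1cc(OCc2ccccc2)ccc1C=O)c1ccc(OCc2ccccc2)cc1
F6 | step 6 | [4-(benzyloxy)-2-({(S)-1-[4-(benzyloxy)phenyl]prop-2-en-1-yl}oxy)phenyl][2,4-bis(benzyloxy)-6-bromophenyl]methanol (carbinol epimers) | C=C[C@H](Oc1cc(OCc2ccccc2)ccc1C(O)c1c(OCc2ccccc2)cc(OCc2ccccc2)cc1Br)c1ccc(OCc2ccccc2)cc1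
F7 | step 7 | 1-[4-(benzyloxy)-2-({(S)-1-[4-(benzyloxy)phenyl]prop-2-en-1-yl}oxy)phenyl]-1-[2,4-bis(benzyloxy)-6-bromophenyl]ethan-1-ol (carbinol epimers) | C=C[C@H](Oc1cc(OCc2ccccc2)ccc1C(C)(O)c1c(OCc2ccccc2)cc(OCc2ccccc2)cc1Br)c1ccc(OCc2ccccc2)cc1
A1 | alternative 1 | 4-(flavan-4-yl)-3-[(E)-3,4-bis(benzyloxy)styryl]cyclobut-2-en-1-one (tri-O-benzyl flavan) | c1ccccc1COc1ccc(cc1)[C@H]1Oc2cc(OCc3ccccc3)ccc2[C@@H](C2C(=O)C=C2/C=C/c2ccc(OCc3ccccc3)c(OCc3ccccc3)c2)[C@@H]1OCc1ccccc1
A2 | alternative 1 | (triisopropylsilyloxy)acetylene | C#CO[Si](C(C)C)(C(C)C)C(C)C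
A3 | alternative 1 | benzannulation product: ring D phenol with D2-OH free and D4-O-triisopropylsilyl | c1ccccc1COc1ccc(cc1)[C@H]1Oc2cc(OCc3ccccc3)ccc2[C@@H](c2c(O)cc(O[Si](C(C)C)(C(C)C)C(C)C)cc2/C=C/c2ccc(OCc3ccccc3)c(OCc3ccccc3)c2)[C@@H]1OCc1ccccc1
A4 | alternative 2 | [4-(benzyloxy)-2-hydroxyphenyl][2,4-bis(benzyloxy)-6-bromophenyl]methanol | Oc1cc(OCc2ccccc2)ccc1C(O)c1c(OCc2ccccc2)cc(OCc2ccccc2)cc1Br
A5 | alternative 2 | ortho-quinone methide from A4 | O=C1C=C(OCc2ccccc2)C=CC1=Cc1c(OCc2ccccc2)cc(OCc2ccccc2)cc1Br
A6 | alternative 2 | (E)-2-[4-(benzyloxy)styryl]-4,4,5,5-tetramethyl-1,3,2-dioxaborolane | c1ccccc1COc1ccc(cc1)/C=C/B1OC(C)(C)C(C)(C)O1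
A7 | alternative 2 | 2,3-trans-3,4-trans 3-(pinacolboryl)flavan | c1ccccc1COc1ccc(cc1)[C@H]1Oc2cc(OCc3ccccc3)ccc2[C@@H](c2c(OCc3ccccc3)cc(OCc3ccccc3)cc2Br)[C@@H]1B1OC(C)(C)C(C)(C)O1
A8 | alternative 3 | D-tyrosine | N[C@H](Cc1ccc(O)cc1)C(O)=O
A9 | alternative 3 | 1,1-diaryl-3-(4-hydroxyphenyl)propan-2-ol with ring A phenol as tert-butyldimethylsilyl ether | Oc1ccc(cc1)C[C@@H](O)[C@@H](c1ccc(OCc2ccccc2)cc1O[Si](C)(C)C(C)(C)C)c1c(OCc2ccccc2)cc(OCc2ccccc2)cc1/C=C/c1ccc(OCc2ccccc2)c(OCc2ccccc2)c1
A10 | alternative 3 | para-quinone methide from A9 | O=C1C=CC(C=C1)=C[C@@H](O)[C@@H](c1ccc(OCc2ccccc2)cc1O[Si](C)(C)C(C)(C)C)c1c(OCc2ccccc2)cc(OCc2ccccc2)cc1/C=C/c1ccc(OCc2ccccc2)c(OCc2ccccc2)c1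
A11 | alternative 3 | penta-O-benzyl ether of 19 with free 4′-OH and 3-OH | Oc1ccc(cc1)[C@H]1Oc2cc(OCc3ccccc3)ccc2[C@@H](c2c(OCc3ccccc3)cc(OCc3ccccc3)cc2/C=C/c2ccc(OCc3ccccc3)c(OCc3ccccc3)c2)[C@@H]1O
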